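## Retrosynthetic overview

1. **Feature.** On the central benzene ring (ring A, carbons a–f), carbon e carries the seven-ring CH2. Its ortho neighbour f is bonded to C3 of the inner dihydrofuran, and f is in turn ortho to carbon a, which carries the furan oxygen. With e at the aldehyde level and masked as a chiral aldimine, the single f–H bond between imine and oxygen can be metalated and added across an enol ether attached to that oxygen.
2. **Last disconnections.** The eight O-methyl groups are removed with BBr3. The outer dihydrofuran is cut at C2'–C3' (chiral dirhodium carbene insertion into a 4-methoxybenzyl ether C–H bond, then acid equilibration of C2'). The carbene carbon comes from ortho-formylation at d of the freed phenol at c.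
3. **Seven-membered ring.** It is cut at C7–ring G: protonation of a 2,4-dimethoxystilbene, made from the aldehyde by Horner–Wadsworth–Emmons olefination, followed by Friedel–Crafts closure.
4. **Inner dihydrofuran.** It is cut at f–C3 (rhodium hydroarylation). The enol ether with cis aryl groups comes from a 1,1-dibromoalkene, by C–O coupling at the bromine trans to the aryl group and then Suzuki coupling at the other bromine.
5. **Ring order.** Inner dihydrofuran (step 6), seven-membered ring (step 9), outer dihydrofuran (step 16). The seven-membered ring has to come before the outer furan, because an aldehyde carrying both furans would have a mirror plane.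

Key step: step 6

**Locants.** Ring A has carbons a (bears the inner furan O), b (CH), c (bears the second O), d, e and f in sequence. The inner furan is O1–C2–C3, with C3 on f. Ring G is the 3,5-dioxygenated ring on C3. C7 is the seven-ring methine on ring G, and C8 is the seven-ring CH2 on e. The outer furan has C2' (on the O at c) and C3' (on d).

**Assumption.** Rh2(R-PTAD)4 is taken as the enantiomer that leads to (3'R), and 1-aminoindane is used as whichever enantiomer gives (2S,3S). Both senses of induction have to be checked on the first run, and the mirror-image catalyst and both hands of the amine are equally available.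

## Route

Step 1
Reactants: 1 3,5-dihydroxybenzaldehyde
Product: 2 3-(benzyloxy)-5-hydroxybenzaldehyde
Conditions: BnBr (1.0 equiv), K2CO3, DMF, rt
Reagents that add atoms: benzyl bromide, BrCc1ccccc1
Why: Williamson etherification with one equivalent of halide gives the mono-ether within a statistical mixture, from which it is separated by chromatography.

Step 2
Reactants: 3 3,5-dimethoxybenzaldehyde
Product: 4 1-(2,2-dibromoethenyl)-3,5-dimethoxybenzene
Conditions: CBr4, PPh3, CH2Cl2, 0 °C
Reagents that add atoms: carbon tetrabromide, BrC(Br)(Br)Br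
Why: Ramirez dibromo-olefination converts a non-enolisable aromatic aldehyde cleanly into the 1,1-dibromoalkene.

Step 3
Reactants: 2 3-(benzyloxy)-5-hydroxybenzaldehyde; 4 1-(2,2-dibromoethenyl)-3,5-dimethoxybenzene
Product: 5 3-(benzyloxy)-5-{[(Z)-1-bromo-2-(3,5-dimethoxyphenyl)ethenyl]oxy}benzaldehyde (Br cis, O trans to the aryl group)
Conditions: CuI (15 mol %), 2,2'-bipyridine (30 mol %), K3PO4, toluene, 110 °C, 4 in slight excess
Reagents that add atoms: none
Why: Copper-catalysed Ullmann-type vinylation of a phenol with a 1,1-dibromoalkene is a known reaction that substitutes, with retention, the more accessible C–Br bond trans to the aryl group, so oxygen ends up trans to the 3,5-dimethoxyphenyl ring, and the weak base in toluene avoids dehydrobromination to the ynol ether.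

Step 4
Reactants: 5 (Z)-bromo enol ether; 6 4-methoxyphenylboronic acid
Product: 7 3-(benzyloxy)-5-{[(E)-2-(3,5-dimethoxyphenyl)-1-(4-methoxyphenyl)ethenyl]oxy}benzaldehyde (the two aryl groups cis)
Conditions: Pd(PPh3)4 (5 mol %), Na2CO3 (aq), DME, 70 °C
Reagents that add atoms: none
Why: Suzuki–Miyaura coupling of an alkenyl bromide proceeds with retention and so places the 4-methoxyphenyl group cis to the 3,5-dimethoxyphenyl group, a geometry that enolate-derived sulfonates of the deoxybenzoin (aryl groups trans) would not deliver.

Step 5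
Reactants: 7 (E)-enol ether aldehyde; 8 1-aminoindane (the enantiomer that furnishes (2S,3S)-11 in step 6)
Product: 9 (E)-aldimine of 7 with 1-aminoindane
Conditions: 4 Å molecular sieves, toluene, rt
Reagents that add atoms: none
Why: Condensation of an aromatic aldehyde with a primary amine over a drying agent gives the (E)-aldimine under neutral conditions, which preserves the acid-sensitive enol ether geometry, and the auxiliary stereocentre is bought in.

Step 6
Reactants: 9 (E)-aldimine of the (E)-1,2-diarylvinyl aryl ether
Product: 11 (2S,3S)-6-(benzyloxy)-3-(3,5-dimethoxyphenyl)-2-(4-methoxyphenyl)-2,3-dihydro-1-benzofuran-4-carbaldehyde, via cyclised aldimine 10 (not isolated)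
Conditions: [RhCl(coe)2]2 (10 mol %), (C5H5)Fe(C5H4PCy2) (30 mol %), toluene, 75 to 100 °C; then 1 M HCl, THF, rt
Reagents that add atoms: water, O
Why: Proposed new method: the aldimine nitrogen binds monovalent rhodium and guides it into the f–H bond (the d–H bond can also be cleaved, but reversibly and with no alkene in reach); the trivalent aryl rhodium hydride then binds the tethered enol ether, hydride migrates to C2 to leave a six-membered rhodacycle with a benzylic Rh–C3 bond, and C–C reductive elimination forms the f–C3 bond. The closest known reaction type is the chiral-aldimine-directed rhodium hydroarylation of aryl enol ethers that carry an ester on the beta carbon, so the new element is an aryl group on that carbon, where eta-3 benzyl stabilisation by the inductively electron-poor 3,5-dimethoxyphenyl ring should take over the role of the ester in holding rhodium on C3. The ring closes in a formal 5-endo-trig mode with both alkene carbons becoming ring members, and bonding to C2 instead would require a four-membered ring. C2 and C3 are tied to each other by the syn addition of aryl and hydrogen, which turns an alkene with cis aryl groups into the trans dihydrofuran. Which trans enantiomer forms depends on the alkene face that rhodium takes, and this is controlled by the indanyl stereocentre held next to the metal. The step therefore needs site selectivity (secured by the tether), retention of alkene geometry (neutral medium) and facial selectivity (auxiliary), and any cis isomer would be corrected at C2 by the acid of step 9.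

Step 7
Reactants: 12 2,4-dimethoxybenzyl alcohol
Product: 13 diethyl (2,4-dimethoxybenzyl)phosphonate
Conditions: P(OEt)3, ZnI2, toluene, reflux
Reagents that add atoms: triethyl phosphite, CCOP(OCC)OCC
Why: The zinc iodide-mediated Michaelis–Arbuzov-type conversion of an electron-rich benzylic alcohol avoids the unstable 2,4-dimethoxybenzyl halide.

Step 8
Reactants: 11 dihydrobenzofuran-4-carbaldehyde; 13 diethyl (2,4-dimethoxybenzyl)phosphonate
Product: 14 (2S,3S)-6-(benzyloxy)-4-[(E)-2-(2,4-dimethoxyphenyl)ethenyl]-3-(3,5-dimethoxyphenyl)-2-(4-methoxyphenyl)-2,3-dihydro-1-benzofuran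
Conditions: 13, NaH, THF, 0 °C; then 11, 0 °C to rt
Reagents that add atoms: none
Why: Horner–Wadsworth–Emmons olefination with the preformed phosphonate anion gives the (E)-stilbene, and the absence of free base protects the doubly benzylic C3–H from deprotonation and ring opening.

Step 9
Reactants: 14 (E)-stilbene
Product: 15 tetracyclic benzyl ether (2S,3S,7S), with C7 bonded to ring G ortho to C3 and the 2,4-dimethoxyphenyl group on C7 cis to H3
Conditions: TFA, CH2Cl2 (dilute), 0 °C to rt
Reagents that add atoms: none
Why: Protonation of the electron-rich stilbene at C8 gives the C7 cation stabilised by the 2,4-dimethoxyphenyl group, which an ortho carbon of ring G traps in an intramolecular Friedel–Crafts alkylation of a type known for 4-styryl-2,3-diaryl-dihydrobenzofurans, and the aryl group takes the pseudo-axial position on the convex face, cis to H3 and away from the neighbouring methoxy group, which sets C7 as S.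

Step 10
Reactants: 15 tetracyclic benzyl ether
Product: 16 tetracyclic phenol (2S,3S,7S), free OH at c
Conditions: H2 (1 atm), Pd/C, EtOAc–MeOH, rt
Reagents that add atoms: none
Why: Neutral hydrogenolysis of the aryl benzyl ether frees the phenol, while the cyclic benzylic C2–O bond and the methyl ethers are left untouched.

Step 11
Reactants: 16 tetracyclic phenol
Product: 17 tetracyclic salicylaldehyde (2S,3S,7S), CHO at d next to the OH at c
Conditions: MgCl2, Et3N, (CH2O)n, MeCN, reflux; then 1 M HCl
Reagents that add atoms: paraformaldehyde (as formaldehyde), C=O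
Why: Casnati–Skattebøl ortho-formylation of the magnesium phenoxide acts only next to the free OH, and of the two ortho sites it should take d, para to the furan oxygen, rather than b between the two oxygens, as 3-alkoxy-5-alkylphenols do.

Step 12
Reactants: 17 tetracyclic salicylaldehyde; 18 4-methoxybenzyl chloride
Product: 19 4-methoxybenzyl ether of 17
Conditions: K2CO3, n-Bu4NI (cat.), DMF, 50 °C
Reagents that add atoms: none
Why: Williamson etherification installs the 4-methoxybenzyl group, whose CH2 and aryl ring become C2' and its substituent.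

Step 13
Reactants: 19 aldehyde 4-methoxybenzyl ether; 20 3,5-dimethoxyphenylmagnesium bromide
Product: 21 diaryl carbinol (both carbinol epimers)
Conditions: THF, 0 °C; then H2O
Reagents that add atoms: none
Why: Grignard addition to the aldehyde brings in the 3,5-dimethoxyphenyl ring, and the mixed carbinol centre is erased in the next step.

Step 14
Reactants: 21 diaryl carbinol
Product: 22 diaryl ketone
Conditions: Dess–Martin periodinane, CH2Cl2, rt
Reagents that add atoms: none
Why: Dess–Martin oxidation of a diaryl carbinol is mild enough for the 4-methoxybenzyl ether and the electron-rich rings, which a quinone oxidant would attack.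

Step 15
Reactants: 22 diaryl ketone
Product: 23 hydrazone of 22 (C=N isomers)
Conditions: N2H4·H2O (excess), AcOH (cat.), n-BuOH, 110 °C
Reagents that add atoms: hydrazine, NN
Why: Hydrazone formation is driven by excess hydrazine and heat because the ketone is flanked by two ortho substituents, and nothing else in the molecule reacts with hydrazine.

Step 16
Reactants: 23 hydrazone
Product: 25 octamethyl ether with cis outer dihydrofuran (2S,3S,7S,2'S,3'R), via diaryldiazomethane 24 (not isolated)
Conditions: MnO2, CH2Cl2, rt; filter; Rh2(R-PTAD)4 (1 mol %), CH2Cl2, 0 °C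
Reagents that add atoms: none
Why: Oxidation gives the diaryldiazomethane, whose dirhodium donor/donor carbene inserts into the benzylic ether C–H bond in a 1,5 manner (the known enantioselective route to cis-2,3-diaryl dihydrobenzofurans), with the chiral carboxylate catalyst setting C3' as R and the concerted insertion placing both aryl groups cis (C2' S), the resident stereocentres being too remote to override it and C7–H being held out of reach by the seven-membered ring.

Step 17
Reactants: 25 cis outer dihydrofuran
Product: 26 octamethyl ether of the target (2S,3S,7S,2'R,3'R)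
Conditions: TFA, CH2Cl2, rt
Reagents that add atoms: none
Why: Acid reversibly ionises the C2'–O bond to the 4-methoxybenzyl cation and reclosure gives the more stable trans isomer (C2' becomes R) with C3' untouched, while the inner furan and C7 already sit at their equilibrium configuration under the same acid as in step 9.

Step 18
Reactants: 26 octamethyl ether
Product: 27 CNP0154047.3 (target)
Conditions: BBr3 (excess), CH2Cl2, −78 °C to rt; then H2O
Reagents that add atoms: none
Why: Boron tribromide cleaves all eight aryl methyl ethers, a deprotection known to spare the dihydrobenzofuran-fused seven-ring skeleton, and it touches no stereocentre beyond equilibria that already favour the given isomer.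

## Compound list

1 | 3,5-dihydroxybenzaldehyde | O=Cc1cc(O)cc(O)c1 | starting material
2 | 3-(benzyloxy)-5-hydroxybenzaldehyde | O=Cc1cc(O)cc(OCc2ccccc2)c1 | intermediate
3 | 3,5-dimethoxybenzaldehyde | COc1cc(C=O)cc(OC)c1 | starting material
4 | 1-(2,2-dibromoethenyl)-3,5-dimethoxybenzene | COc1cc(C=C(Br)Br)cc(OC)c1 | intermediate
5 | 3-(benzyloxy)-5-{[(Z)-1-bromo-2-(3,5-dimethoxyphenyl)ethenyl]oxy}benzaldehyde | COc1cc(/C=C(\Br)Oc2cc(C=O)cc(OCc3ccccc3)c2)cc(OC)c1 | intermediate
6 | 4-methoxyphenylboronic acid | COc1ccc(B(O)O)cc1 | starting material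
7 | 3-(benzyloxy)-5-{[(E)-2-(3,5-dimethoxyphenyl)-1-(4-methoxyphenyl)ethenyl]oxy}benzaldehyde | COc1ccc(/C(Oc2cc(OCc3ccccc3)cc(C=O)c2)=C\c2cc(OC)cc(OC)c2)cc1 | intermediate
8 | 1-aminoindane (one enantiomer; the indanyl centre is drawn without its configuration throughout) | NC1CCc2ccccc21 | starting material
9 | (E)-aldimine of 7 with 1-aminoindane (key-step precursor) | COc1ccc(/C(Oc2cc(OCc3ccccc3)cc(/C=N/C3CCc4ccccc43)c2)=C\c2cc(OC)cc(OC)c2)cc1 | intermediate
10 | 1-indanyl aldimine of 11 (cyclised aldimine, not isolated) | COc1ccc([C@H]2Oc3cc(OCc4ccccc4)cc(/C=N/C4CCc5ccccc54)c3[C@@H]2c2cc(OC)cc(OC)c2)cc1 | intermediate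
11 | (2S,3S)-6-(benzyloxy)-3-(3,5-dimethoxyphenyl)-2-(4-methoxyphenyl)-2,3-dihydro-1-benzofuran-4-carbaldehyde | COc1ccc([C@H]2Oc3cc(OCc4ccccc4)cc(C=O)c3[C@@H]2c2cc(OC)cc(OC)c2)cc1 | intermediate
12 | 2,4-dimethoxybenzyl alcohol | COc1ccc(CO)c(OC)c1 | starting material
13 | diethyl (2,4-dimethoxybenzyl)phosphonate | CCOP(=O)(Cc1ccc(OC)cc1OC)OCC | intermediate
14 | (2S,3S)-6-(benzyloxy)-4-[(E)-2-(2,4-dimethoxyphenyl)ethenyl]-3-(3,5-dimethoxyphenyl)-2-(4-methoxyphenyl)-2,3-dihydro-1-benzofuran | COc1ccc([C@H]2Oc3cc(OCc4ccccc4)cc(/C=C/c4ccc(OC)cc4OC)c3[C@@H]2c2cc(OC)cc(OC)c2)cc1 | intermediate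
15 | tetracyclic benzyl ether (2S,3S,7S): (1S,8S,16S)-12-(benzyloxy)-8-(2,4-dimethoxyphenyl)-4,6-dimethoxy-16-(4-methoxyphenyl)-15-oxatetracyclo[8.6.1.0(2,7).0(14,17)]heptadeca-2(7),3,5,10(17),11,13-hexaene | COc1ccc([C@H]2Oc3cc(OCc4ccccc4)cc4c3[C@@H]2c2cc(OC)cc(OC)c2[C@H](c2ccc(OC)cc2OC)C4)cc1 | intermediate
16 | tetracyclic phenol (2S,3S,7S): 15 with OH in place of OBn at c | COc1ccc([C@H]2Oc3cc(O)cc4c3[C@@H]2c2cc(OC)cc(OC)c2[C@H](c2ccc(OC)cc2OC)C4)cc1 | intermediate
17 | tetracyclic salicylaldehyde (2S,3S,7S): 16 with CHO at d | COc1ccc([C@H]2Oc3cc(O)c(C=O)c4c3[C@@H]2c2cc(OC)cc(OC)c2[C@H](c2ccc(OC)cc2OC)C4)cc1 | intermediate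
18 | 4-methoxybenzyl chloride | COc1ccc(CCl)cc1 | starting material
19 | 17 with the OH at c as its 4-methoxybenzyl ether | COc1ccc([C@H]2Oc3cc(OCc4ccc(OC)cc4)c(C=O)c4c3[C@@H]2c2cc(OC)cc(OC)c2[C@H](c2ccc(OC)cc2OC)C4)cc1 | intermediate
20 | 3,5-dimethoxyphenylmagnesium bromide (commercial THF solution) | COc1cc(OC)cc([Mg]Br)c1 | starting material
21 | diaryl carbinol: 19 with CH(OH)(3,5-dimethoxyphenyl) at d, both epimers | COc1ccc([C@H]2Oc3cc(OCc4ccc(OC)cc4)c(C(O)c4cc(OC)cc(OC)c4)c4c3[C@@H]2c2cc(OC)cc(OC)c2[C@H](c2ccc(OC)cc2OC)C4)cc1 | intermediate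
22 | diaryl ketone: 3,5-dimethoxybenzoyl group at d | COc1ccc([C@H]2Oc3cc(OCc4ccc(OC)cc4)c(C(=O)c4cc(OC)cc(OC)c4)c4c3[C@@H]2c2cc(OC)cc(OC)c2[C@H](c2ccc(OC)cc2OC)C4)cc1 | intermediate
23 | hydrazone of 22 (C=N isomers) | COc1ccc([C@H]2Oc3cc(OCc4ccc(OC)cc4)c(C(=NN)c4cc(OC)cc(OC)c4)c4c3[C@@H]2c2cc(OC)cc(OC)c2[C@H](c2ccc(OC)cc2OC)C4)cc1 | intermediate
24 | diaryldiazomethane from 23 (not isolated) | COc1ccc([C@H]2Oc3cc(OCc4ccc(OC)cc4)c(C(=[N+]=[N-])c4cc(OC)cc(OC)c4)c4c3[C@@H]2c2cc(OC)cc(OC)c2[C@H](c2ccc(OC)cc2OC)C4)cc1 | intermediate
25 | octamethyl ether with cis outer dihydrofuran (2S,3S,7S,2'S,3'R) | COc1ccc([C@H]2Oc3cc4c(c5c3[C@@H]2c2cc(OC)cc(OC)c2[C@H](c2ccc(OC)cc2OC)C5)[C@@H](c2cc(OC)cc(OC)c2)[C@@H](c2ccc(OC)cc2)O4)cc1 | intermediate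
26 | octamethyl ether of the target (2S,3S,7S,2'R,3'R), both dihydrofurans trans | COc1ccc([C@H]2Oc3cc4c(c5c3[C@@H]2c2cc(OC)cc(OC)c2[C@H](c2ccc(OC)cc2OC)C5)[C@@H](c2cc(OC)cc(OC)c2)[C@H](c2ccc(OC)cc2)O4)cc1 | intermediate
27 | CNP0154047.3 (2S,3S,7S,2'R,3'R) | Oc1ccc([C@H]2Oc3cc4c(c5c3[C@@H]2c2cc(O)cc(O)c2[C@H](c2ccc(O)cc2O)C5)[C@@H](c2cc(O)cc(O)c2)[C@H](c2ccc(O)cc2)O4)cc1 | target

## Step count and risks

Total steps: 18. Longest linear sequence: 16 (steps 1, 3–6 and 8–18; steps 2 and 7 are side branches).

**Step 6 (the step that goes beyond known chemistry).**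
- The hindered alkene lacks an activating ester and may fail to insert.
- The rhodium alkyl may expel the aryloxide from C2 by beta-elimination, which cleaves the tether.
- Reversible insertion with the opposite regiochemistry may scramble the alkene geometry.
- The auxiliary may discriminate poorly between the two alkene faces.

The fallback sets out from 2 and returns at 11. It runs the directed hydroarylation on the ester-bearing enol ether, for which the reaction is established, and brings in ring G afterwards.
- Phenol 2 is added to methyl 3-(4-methoxyphenyl)propiolate (K2CO3, DMF, anti conjugate addition) to give methyl (Z)-3-[3-(benzyloxy)-5-formylphenoxy]-3-(4-methoxyphenyl)acrylate F1.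
- Condensation with 8 gives its aldimine F2, with the enantiomer of the amine chosen for the (2S,3R) product of the ring closure.
- The catalyst of step 6 closes the ring to the cis cyclised aldimine F3, which is hydrolysed on work-up to the (2S,3R) cis ester aldehyde F4.
- LiOH gives the carboxylic acid F5. C3 may epimerise here, which does not matter.
- Esterification with tetrachloro-N-hydroxyphthalimide and diisopropylcarbodiimide gives the redox-active ester F6.
- Nickel-catalysed decarboxylative arylation with 3,5-dimethoxyphenylboronic acid (NiCl2·6H2O, 4,4'-di-tert-butyl-2,2'-bipyridine, Et3N, dioxane–DMF, 75 °C) passes through the planar C3 radical. This radical is arylated anti to the C2 aryl group, so C2 alone carries the stereochemical information and 11 results.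

**Step 9.**
- Acid may ionise the C2–O bond of the dihydrofuran in competition with alkene protonation and start a skeletal rearrangement.
- The cation may alkylate a second molecule.
- Ring closure may show poor facial selectivity at C7.

The fallback sets out from 11 and returns at 15. It closes the ring first and adds the resorcinol ring from outside.
- Wittig reaction with (methoxymethyl)triphenylphosphonium chloride and KHMDS gives the methyl enol ether F7.
- Mild aqueous acid gives the arylacetaldehyde F8.
- BF3·OEt2 in CH2Cl2 at low temperature, in the presence of 1,3-dimethoxybenzene, induces intramolecular Friedel–Crafts hydroxyalkylation by ring G to the seven-ring carbinol F9, which need not be isolated.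
- Ionisation of F9 gives a ring cation stabilised by the two methoxy groups of ring G. 1,3-Dimethoxybenzene attacks it through its C4 from the open convex face, which again places the aryl group cis to H3.
- If the external arene attacks the aldehyde first, the cation of step 9 results and closes to the same product.

**Step 16 (with its feeder, step 15).**
- Hydrazone formation on the doubly ortho-substituted ketone may stall.
- The diazo compound may go to azine or back to the ketone.
- Catalyst and substrate may be mismatched, giving poor facial selectivity at C3'.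

The fallback sets out from 22 and returns at 26, bypassing steps 15–17.
- Corey–Chaykovsky methylenation (Me3SI, NaH, DMSO–THF) gives the 1,1-diaryl epoxide F10.
- ZnI2 induces Meinwald rearrangement to the diarylacetaldehyde F11.
- 4-Methoxyphenylmagnesium bromide adds to give the secondary alcohol F12.
- Hydrogenolysis (H2, Pd/C) of the 4-methoxybenzyl ether frees the phenol alcohol F13.
- Brief treatment with TFA ionises the 4-methoxybenzylic alcohol, and the phenol closes the ring trans to the C3' aryl group.
- C3' is not controlled in this sequence, so 26 forms together with its (2'S,3'S) diastereomer F14. The two are separated by chromatography, which is possible because the fixed inner stereocentres make them diastereomers.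

## Further compounds

F1 | step 6 | methyl (Z)-3-[3-(benzyloxy)-5-formylphenoxy]-3-(4-methoxyphenyl)acrylate | COC(=O)/C=C(\Oc1cc(C=O)cc(OCc2ccccc2)c1)c1ccc(OC)cc1
F2 | step 6 | (E)-aldimine of F1 with 1-aminoindane | COC(=O)/C=C(\Oc1cc(/C=N/C2CCc3ccccc32)cc(OCc2ccccc2)c1)c1ccc(OC)cc1
F3 | step 6 | cis cyclised aldimine, 1-indanyl aldimine of F4 | COc1ccc([C@H]2Oc3cc(OCc4ccccc4)cc(/C=N/C4CCc5ccccc54)c3[C@H]2C(=O)OC)cc1
F4 | step 6 | methyl (2S,3R)-6-(benzyloxy)-4-formyl-2-(4-methoxyphenyl)-2,3-dihydro-1-benzofuran-3-carboxylate | COc1ccc([C@H]2Oc3cc(OCc4ccccc4)cc(C=O)c3[C@H]2C(=O)OC)cc1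
F5 | step 6 | (2S)-6-(benzyloxy)-4-formyl-2-(4-methoxyphenyl)-2,3-dihydro-1-benzofuran-3-carboxylic acid, C3 epimers | COc1ccc([C@H]2Oc3cc(OCc4ccccc4)cc(C=O)c3C2C(=O)O)cc1
F6 | step 6 | tetrachlorophthalimido ester of F5 | COc1ccc([C@H]2Oc3cc(OCc4ccccc4)cc(C=O)c3C2C(=O)ON2C(=O)c3c(Cl)c(Cl)c(Cl)c(Cl)c3C2=O)cc1
F7 | step 9 | 2-methoxyethenyl compound from 11, alkene isomers | COc1ccc([C@H]2Oc3cc(OCc4ccccc4)cc(C=COC)c3[C@@H]2c2cc(OC)cc(OC)c2)cc1
F8 | step 9 | (2S,3S)-dihydrobenzofuran-4-ylacetaldehyde, one-carbon homologue of 11 | COc1ccc([C@H]2Oc3cc(OCc4ccccc4)cc(CC=O)c3[C@@H]2c2cc(OC)cc(OC)c2)cc1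
F9 | step 9 | seven-ring carbinol, OH on C7, epimers | COc1ccc([C@H]2Oc3cc(OCc4ccccc4)cc4c3[C@@H]2c2cc(OC)cc(OC)c2C(O)C4)cc1
F10 | step 16 | 1,1-diaryl epoxide from 22 | COc1ccc([C@H]2Oc3cc(OCc4ccc(OC)cc4)c(C4(CO4)c4cc(OC)cc(OC)c4)c4c3[C@@H]2c2cc(OC)cc(OC)c2[C@H](c2ccc(OC)cc2OC)C4)cc1
F11 | step 16 | diarylacetaldehyde, C3' epimers | COc1ccc([C@H]2Oc3cc(OCc4ccc(OC)cc4)c(C(C=O)c4cc(OC)cc(OC)c4)c4c3[C@@H]2c2cc(OC)cc(OC)c2[C@H](c2ccc(OC)cc2OC)C4)cc1
F12 | step 16 | secondary alcohol from F11 and 4-methoxyphenylmagnesium bromide, epimers | COc1ccc([C@H]2Oc3cc(OCc4ccc(OC)cc4)c(C(C(O)c4ccc(OC)cc4)c4cc(OC)cc(OC)c4)c4c3[C@@H]2c2cc(OC)cc(OC)c2[C@H](c2ccc(OC)cc2OC)C4)cc1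
F13 | step 16 | phenol alcohol, F12 without the 4-methoxybenzyl group | COc1ccc([C@H]2Oc3cc(O)c(C(C(O)c4ccc(OC)cc4)c4cc(OC)cc(OC)c4)c4c3[C@@H]2c2cc(OC)cc(OC)c2[C@H](c2ccc(OC)cc2OC)C4)cc1
F14 | step 16 | (2S,3S,7S,2'S,3'S) diastereomer of 26 | COc1ccc([C@H]2Oc3cc4c(c5c3[C@@H]2c2cc(OC)cc(OC)c2[C@H](c2ccc(OC)cc2OC)C5)[C@H](c2cc(OC)cc(OC)c2)[C@@H](c2ccc(OC)cc2)O4)cc1
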